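The oxolane is traced back to an α-methylene-γ-lactone in which C2 is the carbonyl carbon and the C3 methyl an exocyclic methylene. The key step exploits the anti relationship between the C5 carbinol carbon (bearing ring B, the 4-hydroxy-3,5-dimethoxyphenyl ring) and the C4 methyl, next to C3: a chiral-phosphoric-acid-catalysed crotylboration of O-benzylsyringaldehyde with a Z-configured 2-(ethoxycarbonyl)crotyl pinacolboronate forms C4–C5 with both stereocentres, and the borate then closes O1–C2 to the five-membered ring. The precursors are thus an aryl aldehyde and a boronate whose methyl is trans to CH2B. Hydrogenation (C3), reductive acetylation, arylation with veratrole (C2) and debenzylation complete the target.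

Key step: step 3

Numbering used throughout: O1, C2 (3,4-dimethoxyphenyl), C3 (methyl), C4 (methyl), C5 (ring B). The target is (2S,3S,4R,5R), which is 2,3-trans, 3,4-cis, 4,5-trans, with the two aryl groups cis to each other.

Assumption: the (R)-configured acid is taken to direct the boronate to the Re face of the aldehyde, as it does for simple allyl and crotyl pinacolboronates; if this boronate shows the opposite sense, the (S)-acid is used and nothing else changes.

Step 1
Reactants: 1 4-hydroxy-3,5-dimethoxybenzaldehyde (syringaldehyde)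
Product: 2 4-(benzyloxy)-3,5-dimethoxybenzaldehyde
Conditions: BnBr, K2CO3, DMF, rt
Reagents that add atoms: benzyl bromide, BrCc1ccccc1
Why: Williamson ether synthesis on the phenoxide, which K2CO3 forms without touching the aldehyde.

Step 2
Reactants: 3 ethyl but-2-ynoate; 4 2-(iodomethyl)-4,4,5,5-tetramethyl-1,3,2-dioxaborolane
Product: 6 ethyl (Z)-2-[(4,4,5,5-tetramethyl-1,3,2-dioxaborolan-2-yl)methyl]but-2-enoate, via vinylalane 5 (not isolated)
Conditions: i-Bu2AlH, HMPA, THF, 0 °C; then 4, 0 °C → rt
Reagents that add atoms: none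
Why: Conjugate hydroalumination puts hydride on C3 and aluminium on C2 of the ynoate from the same side, and the α-alumino enoate 5 is alkylated by the iodomethylboronate with retention (alkenyl transfer to boron and 1,2-shift with loss of iodide, a Matteson-type homologation), so the methyl ends cis to the ester and trans to CH2B (Z).

Step 3
Reactants: 2 4-(benzyloxy)-3,5-dimethoxybenzaldehyde; 6 ethyl (Z)-2-[(4,4,5,5-tetramethyl-1,3,2-dioxaborolan-2-yl)methyl]but-2-enoate
Product: 8 (4R,5R)-5-[4-(benzyloxy)-3,5-dimethoxyphenyl]-4-methyl-3-methylideneoxolan-2-one, via borate ester 7 (not isolated)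
Conditions: 6 (1.3 equiv), (R)-3,3'-bis(2,4,6-triisopropylphenyl)-1,1'-binaphthyl-2,2'-diyl hydrogen phosphate (10 mol%), toluene, 0 °C → rt; then (1S)-camphor-10-sulfonic acid (10 mol%) once 2 is consumed, rt
Reagents that add atoms: none
Why: The phosphoric acid activates the pinacol boronate by a hydrogen bond from P–OH to a boronate oxygen while its P=O oxygen holds the formyl hydrogen, so the allyl unit is transferred within a closed six-membered chair (Zimmerman–Traxler type) in which boron is bound to the carbonyl oxygen, the aryl group is equatorial and the γ-carbon of the boronate forms C4–C5. The closest known reaction types are the chiral-phosphoric-acid-catalysed allyl- and crotylboration of aldehydes with pinacol boronates and the Brønsted-acid-catalysed addition of 2-alkoxycarbonyl allylboronates to aldehydes that ends in α-methylene-γ-lactones. The ring is closed by 5-exo-trig acyl substitution, in which the boron-bound C5 oxygen of borate 7 attacks the ester carbonyl (O1–C2) and ethoxide passes to boron, the sulfonic acid added at the end serving only to complete this lactonisation. C5 is set by the catalyst, whose (R)-binaphthyl pocket should expose the Re face of the aldehyde, and C4 is set relative to C5 by the olefin geometry, because the methyl trans to CH2B sits equatorial in the chair and ends anti to the new C–O bond, which after ring closure is the 4,5-trans lactone. The step needs enantioface selectivity and anti selectivity; the first is secured because the ester makes boronate 6 inert towards the aldehyde without acid at this temperature, so that no racemic background competes, and the second by the geometrically pure Z-olefin from step 2.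

Step 4
Reactants: 8 (4R,5R)-5-[4-(benzyloxy)-3,5-dimethoxyphenyl]-4-methyl-3-methylideneoxolan-2-one
Product: 9 (3S,4R,5R)-5-[4-(benzyloxy)-3,5-dimethoxyphenyl]-3,4-dimethyloxolan-2-one
Conditions: H2 (1 atm), RhCl(PPh3)3 (5 mol%), toluene–EtOH (1:1), rt
Reagents that add atoms: none
Why: Homogeneous hydrogenation with RhCl(PPh3)3 reduces the unhindered 1,1-disubstituted alkene without hydrogenolysis of the benzyl ether, and hydrogen should reach C3 from the face opposite the neighbouring C4 methyl, so that the new C3 methyl is cis to it (3S).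

Step 5
Reactants: 9 (3S,4R,5R)-5-[4-(benzyloxy)-3,5-dimethoxyphenyl]-3,4-dimethyloxolan-2-one
Product: 11 (3S,4R,5R)-5-[4-(benzyloxy)-3,5-dimethoxyphenyl]-3,4-dimethyloxolan-2-yl acetate (both C2 epimers), via aluminium lactolate 10 (not isolated)
Conditions: i-Bu2AlH (1.1 equiv), CH2Cl2, −78 °C; then pyridine, 4-(dimethylamino)pyridine, Ac2O, −78 → 0 °C
Reagents that add atoms: acetic anhydride, CC(=O)OC(C)=O
Why: In this one-pot reductive acetylation the tetrahedral aluminium hemiacetal 10 is stable at −78 °C and is acylated in the flask before it can open to the hydroxy aldehyde and epimerise C3, while the C2 configuration is irrelevant because step 6 erases it.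

Step 6
Reactants: 11 (3S,4R,5R)-5-[4-(benzyloxy)-3,5-dimethoxyphenyl]-3,4-dimethyloxolan-2-yl acetate; 12 1,2-dimethoxybenzene (veratrole)
Product: 14 (2S,3S,4R,5R)-5-[4-(benzyloxy)-3,5-dimethoxyphenyl]-2-(3,4-dimethoxyphenyl)-3,4-dimethyloxolane, via oxocarbenium ion 13 (not isolated)
Conditions: 12 (5 equiv), BF3·OEt2 (1.5 equiv), CH2Cl2, −78 → −40 °C
Reagents that add atoms: none
Why: BF3·OEt2 ionises the anomeric acetate to the ring oxocarbenium ion 13, which veratrole should attack in a Friedel–Crafts arylation through the position para to a methoxy group and from the face of C2 opposite the adjacent C3 methyl (both methyls lie on the other face), giving the 2,3-trans product (2S).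

Step 7
Reactants: 14 (2S,3S,4R,5R)-5-[4-(benzyloxy)-3,5-dimethoxyphenyl]-2-(3,4-dimethoxyphenyl)-3,4-dimethyloxolane
Product: 15 (2S,3S,4R,5R)-2-(3,4-dimethoxyphenyl)-5-(4-hydroxy-3,5-dimethoxyphenyl)-3,4-dimethyloxolane, also named 4-[(2R,3R,4S,5S)-5-(3,4-dimethoxyphenyl)-3,4-dimethyloxolan-2-yl]-2,6-dimethoxyphenol
Conditions: H2 (1 atm), 10% Pd/C, EtOAc, rt
Reagents that add atoms: none
Why: Hydrogenolysis of the aryl benzyl ether over Pd/C in a neutral solvent should be faster than cleavage of the two benzylic C–O bonds of the ring, so the phenol is freed without touching a stereocentre.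

Compound list
1 | 4-hydroxy-3,5-dimethoxybenzaldehyde (syringaldehyde) | COc1cc(C=O)cc(OC)c1O | starting material
2 | 4-(benzyloxy)-3,5-dimethoxybenzaldehyde | COc1cc(C=O)cc(OC)c1OCc1ccccc1 | intermediate
3 | ethyl but-2-ynoate | CC#CC(=O)OCC | starting material
4 | 2-(iodomethyl)-4,4,5,5-tetramethyl-1,3,2-dioxaborolane | ICB1OC(C)(C)C(C)(C)O1 | starting material
5 | ethyl (E)-2-[bis(2-methylpropyl)alumanyl]but-2-enoate (H and Al cis; not isolated) | C/C=C(/[Al](CC(C)C)CC(C)C)C(=O)OCC | intermediate
6 | ethyl (Z)-2-[(4,4,5,5-tetramethyl-1,3,2-dioxaborolan-2-yl)methyl]but-2-enoate | C/C=C(/CB1OC(C)(C)C(C)(C)O1)C(=O)OCC | intermediate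
7 | ethyl (3R,4R)-4-[4-(benzyloxy)-3,5-dimethoxyphenyl]-3-methyl-2-methylidene-4-[(4,4,5,5-tetramethyl-1,3,2-dioxaborolan-2-yl)oxy]butanoate (not isolated) | CC1(C)OB(O[C@@H](c2cc(OC)c(OCc3ccccc3)c(OC)c2)[C@H](C)C(=C)C(=O)OCC)OC1(C)C | intermediate
8 | (4R,5R)-5-[4-(benzyloxy)-3,5-dimethoxyphenyl]-4-methyl-3-methylideneoxolan-2-one | O=C1O[C@@H](c2cc(OC)c(OCc3ccccc3)c(OC)c2)[C@H](C)C1=C | intermediate
9 | (3S,4R,5R)-5-[4-(benzyloxy)-3,5-dimethoxyphenyl]-3,4-dimethyloxolan-2-one | O=C1O[C@@H](c2cc(OC)c(OCc3ccccc3)c(OC)c2)[C@H](C)[C@@H]1C | intermediate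
10 | {[(3S,4R,5R)-5-[4-(benzyloxy)-3,5-dimethoxyphenyl]-3,4-dimethyloxolan-2-yl]oxy}bis(2-methylpropyl)alumane (C2 epimers; not isolated) | CC(C)C[Al](CC(C)C)OC1O[C@@H](c2cc(OC)c(OCc3ccccc3)c(OC)c2)[C@H](C)[C@@H]1C | intermediate
11 | (3S,4R,5R)-5-[4-(benzyloxy)-3,5-dimethoxyphenyl]-3,4-dimethyloxolan-2-yl acetate (C2 epimers) | CC(=O)OC1O[C@@H](c2cc(OC)c(OCc3ccccc3)c(OC)c2)[C@H](C)[C@@H]1C | intermediate
12 | 1,2-dimethoxybenzene (veratrole) | COc1ccccc1OC | starting material
13 | (2R,3R,4S)-2-[4-(benzyloxy)-3,5-dimethoxyphenyl]-3,4-dimethyl-3,4-dihydro-2H-furan-1-ium (ring oxocarbenium ion; not isolated) | [CH]1=[O+][C@@H](c2cc(OC)c(OCc3ccccc3)c(OC)c2)[C@H](C)[C@@H]1C | intermediate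
14 | (2S,3S,4R,5R)-5-[4-(benzyloxy)-3,5-dimethoxyphenyl]-2-(3,4-dimethoxyphenyl)-3,4-dimethyloxolane | COc1ccc([C@H]2O[C@@H](c3cc(OC)c(OCc4ccccc4)c(OC)c3)[C@H](C)[C@@H]2C)cc1OC | intermediate
15 | (2S,3S,4R,5R)-2-(3,4-dimethoxyphenyl)-5-(4-hydroxy-3,5-dimethoxyphenyl)-3,4-dimethyloxolane | COc1ccc([C@H]2O[C@@H](c3cc(OC)c(O)c(OC)c3)[C@H](C)[C@@H]2C)cc1OC | target

Total step count: 7. Longest linear sequence: 6 steps (steps 1, 3, 4, 5, 6 and 7 from syringaldehyde); step 2 is a one-step branch that joins at step 3.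

Steps most likely to fail

Step 3. The ester-deactivated boronate may turn over too slowly under the weak chiral acid, and raising the temperature to compensate would erode enantioface selectivity. The fallback replaces catalyst control by reagent control and sets out from 2. Brown crotylboration with (E)-crotyldiisopinocampheylborane (trans-but-2-ene, n-BuLi, KOt-Bu, then (+)-B-methoxydiisopinocampheylborane from (−)-α-pinene and BF3·OEt2; −78 °C; NaOH, H2O2), the antipode expected to add to the Re face, should give (1R,2R)-1-[4-(benzyloxy)-3,5-dimethoxyphenyl]-2-methylbut-3-en-1-ol F1. Hydroboration with 9-borabicyclo[3.3.1]nonane and oxidation (NaOH, H2O2) leads to (1R,2R)-1-[4-(benzyloxy)-3,5-dimethoxyphenyl]-2-methylbutane-1,4-diol F2. Selective oxidation of the primary alcohol (2,2,6,6-tetramethylpiperidin-1-oxyl, PhI(OAc)2, CH2Cl2) closes (4R,5R)-5-[4-(benzyloxy)-3,5-dimethoxyphenyl]-4-methyloxolan-2-one F3. Mannich reaction (LiN(SiMe3)2, THF, −78 °C, then dimethylmethyleneiminium iodide) gives (4R,5R)-5-[4-(benzyloxy)-3,5-dimethoxyphenyl]-3-[(dimethylamino)methyl]-4-methyloxolan-2-one F4. Quaternisation with MeI forms {[(4R,5R)-5-[4-(benzyloxy)-3,5-dimethoxyphenyl]-4-methyl-2-oxooxolan-3-yl]methyl}trimethylammonium iodide F5, which eliminates with NaHCO3 and returns to the route at 8.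

Step 6. The attack on the oxocarbenium ion may show poor facial selectivity, the ion may lose its C3 configuration by deprotonation to the enol ether, or the Lewis acid may open the product ring at C5 and lead to cyclisation onto an arene. The fallback forms the C2–aryl bond with an organometallic and closes the ring afterwards; it sets out from 9. Reduction (i-Bu2AlH, CH2Cl2, −78 °C, aqueous work-up) gives (3S,4R,5R)-5-[4-(benzyloxy)-3,5-dimethoxyphenyl]-3,4-dimethyloxolan-2-ol F6. Addition of 3,4-dimethoxyphenylmagnesium bromide (3 equiv, THF, 0 °C) gives (1R,2R,3S)-1-[4-(benzyloxy)-3,5-dimethoxyphenyl]-4-(3,4-dimethoxyphenyl)-2,3-dimethylbutane-1,4-diol F7 as a mixture at the new carbinol. MsCl and Et3N (CH2Cl2, 0 °C) convert the more electron-rich veratryl carbinol into (2S,3R,4R)-4-[4-(benzyloxy)-3,5-dimethoxyphenyl]-1-(3,4-dimethoxyphenyl)-4-hydroxy-2,3-dimethylbutyl methanesulfonate F8. This mesylate should ionise and be captured by the C5 hydroxyl, with C5 retained and the aryl group settling trans to the C3 methyl, which returns to the route at 14.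

Step 4. Hydrogen delivery may show poor facial selectivity, or the double bond may migrate into the ring, which would erase C4. The fallback replaces hydrogenation by conjugate hydride addition and kinetic protonation; it sets out from 8. LiBH(s-Bu)3 (THF, −78 °C) should give lithium (4R,5R)-5-[4-(benzyloxy)-3,5-dimethoxyphenyl]-3,4-dimethyl-4,5-dihydrofuran-2-olate F9, which is protonated at −78 °C with saturated aqueous NH4Cl on the face opposite the C4 methyl and returns to the route at 9.

Further compounds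
F1 | step 3 | (1R,2R)-1-[4-(benzyloxy)-3,5-dimethoxyphenyl]-2-methylbut-3-en-1-ol | O[C@@H](c1cc(OC)c(OCc2ccccc2)c(OC)c1)[C@H](C)C=C
F2 | step 3 | (1R,2R)-1-[4-(benzyloxy)-3,5-dimethoxyphenyl]-2-methylbutane-1,4-diol | O[C@@H](c1cc(OC)c(OCc2ccccc2)c(OC)c1)[C@H](C)CCO
F3 | step 3 | (4R,5R)-5-[4-(benzyloxy)-3,5-dimethoxyphenyl]-4-methyloxolan-2-one | O=C1O[C@@H](c2cc(OC)c(OCc3ccccc3)c(OC)c2)[C@H](C)C1
F4 | step 3 | (4R,5R)-5-[4-(benzyloxy)-3,5-dimethoxyphenyl]-3-[(dimethylamino)methyl]-4-methyloxolan-2-one (C3 epimers) | O=C1O[C@@H](c2cc(OC)c(OCc3ccccc3)c(OC)c2)[C@H](C)C1CN(C)C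
F5 | step 3 | {[(4R,5R)-5-[4-(benzyloxy)-3,5-dimethoxyphenyl]-4-methyl-2-oxooxolan-3-yl]methyl}trimethylammonium iodide | O=C1O[C@@H](c2cc(OC)c(OCc3ccccc3)c(OC)c2)[C@H](C)C1C[N+](C)(C)C.[I-]
F6 | step 6 | (3S,4R,5R)-5-[4-(benzyloxy)-3,5-dimethoxyphenyl]-3,4-dimethyloxolan-2-ol (C2 epimers) | OC1O[C@@H](c2cc(OC)c(OCc3ccccc3)c(OC)c2)[C@H](C)[C@@H]1C
F7 | step 6 | (1R,2R,3S)-1-[4-(benzyloxy)-3,5-dimethoxyphenyl]-4-(3,4-dimethoxyphenyl)-2,3-dimethylbutane-1,4-diol (C4 epimers) | O[C@@H](c1cc(OC)c(OCc2ccccc2)c(OC)c1)[C@H](C)[C@H](C)C(O)c1ccc(OC)c(OC)c1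
F8 | step 6 | (2S,3R,4R)-4-[4-(benzyloxy)-3,5-dimethoxyphenyl]-1-(3,4-dimethoxyphenyl)-4-hydroxy-2,3-dimethylbutyl methanesulfonate (C1 epimers) | O[C@@H](c1cc(OC)c(OCc2ccccc2)c(OC)c1)[C@H](C)[C@H](C)C(OS(C)(=O)=O)c1ccc(OC)c(OC)c1
F9 | step 4 | lithium (4R,5R)-5-[4-(benzyloxy)-3,5-dimethoxyphenyl]-3,4-dimethyl-4,5-dihydrofuran-2-olate | [Li]OC=1O[C@@H](c2cc(OC)c(OCc3ccccc3)c(OC)c2)[C@H](C)C=1C
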